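## The problem

Compound 21 is a flavonol: a 4H-chromen-4-one, with ring A fused to the pyranone ring C through C4a–C8a, that carries ring B on C2 through the C2–C1' bond. Seven ring carbons bear oxygen: free hydroxyls at C3, C5, C8, C3' and C5', and methyl ethers at C7 and C4'. There is no stereocentre, so nothing has to be controlled in space and no centre can direct another; the difficulty is entirely regiochemical. The two methyl ethers must be told apart from five hydroxyls, which rules out a late global demethylation. The methyl groups must therefore be in place early, and every other oxygen must travel as an ether that is removed under conditions that spare O–CH3. Ring A is a fully differentiated 1,2,3,5-tetraoxygenated benzene, and its carbonyl-bearing carbon (C4a) has to be placed between O1 and O5 and nowhere else. The free compound is fragile: the 5,8-dihydroxy pair is a hydroquinone that air and base convert to the quinone, and the 3-hydroxychromone is degraded by oxidants and opened at C2 by hot alkali, so the last step must be neutral and reductive. The enabling feature is ring B. With C3'–OH, C4'–OMe and C5'–OH around a ring joined at C1', it is a 5-substituted 2-methoxyresorcinol, that is, the dehydrated and enolized form of a hexane-1,3,5-trione with methoxy on C4 whose C1 ketone sits on C2 of the chromone. Because C4' is blocked and ring B is symmetric about the C1'–C4' axis, a single aldol closure (C6 onto C1) is the only six-membered option.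

## Retrosynthesis

**21 to 20.** The three benzylic C–O bonds at O3, O5 and O8 are cut. Methyl protection could not be distinguished from the two ethers that must stay, and silyl or acetal groups would not survive the organolithium, enolate and acid steps ahead. Benzyl ethers tolerate all of these and fall to neutral hydrogenolysis, which leaves O–CH3 and the C2=C3 bond alone and cannot oxidize the hydroquinone. Compound 20 is no simpler in skeleton but is air-stable. The forward step has only to remove three groups cleanly with air excluded.

**20 to 18 (key disconnection).** The C1'–C6' bond is cut and the aromatic unsaturation of ring B is traded for three ketones, giving triketone 18. The neighbouring cuts, C2–C1' (aryl–chromone coupling) or closure of ring C onto a finished ring B, both need a separately made and differentially protected gallate-type arene. Here the 3',5'-dihydroxy-4'-methoxy pattern is written into the chain and ring B needs no protecting group. The precursor has one ring fewer, and its six ring B carbons arrive as one ester carbon plus a five-carbon diketone. The forward reaction must make the C6 enolate add to the C1 ketone in preference to O-cyclization or chain cleavage.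

**18 to 13 and 16.** The chain bond between the chromone-bound carbonyl (C1) and the methylene (C2) is cut, giving chromone ester 13 and the terminal carbanion of dianion 17, generated from diketone 16. Cutting C2–C3 or C3–C4 instead would require regioselective enolization of an unsymmetrical α-methoxy ketone. Diketone 16 is symmetrical, so its dianion has only one kind of terminal carbon. The forward reaction must attack the ester carbonyl and not C2 or C4 of the chromone.

**16 to 15 to 14.** The C3–OMe bond is cut (carbenoid O–H insertion), then the diazo group is removed back to acetylacetone 14. C-acetylating an unsymmetrical methoxy ketone would again raise an enolization question. Starting from symmetrical 14, the methoxy group can only end on the central carbon.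

**13 to 10 and 11.** The O1–C2 and C2–C3 bonds of ring C are cut. Diethyl oxalate 11 supplies C2 and the ester, and the 3-oxygen is already present in ketone 10 as its benzyl ether. The alternative, closing ring C by acylating the arene at C4a late, would move the regiochemical problem of ring A to a more valuable intermediate. Ketone 10 is monocyclic. The forward step asks for a crossed Claisen condensation (via diketo ester 12) and an acid that removes the phenol protecting group and dehydrates without touching benzyl ethers.

**10 to 7 and 8.** The aryl–carbonyl bond is cut. A Friedel–Crafts, Hoesch or Fries reaction on phenol 6 would have to choose between two triply activated ring positions, and the Lewis acids involved threaten the benzyl ethers. Directed metalation of the methoxymethyl ether 7 instead uses the acetal oxygen to select the one hydrogen ortho to it (via aryllithium 9), and Weinreb amide 8 stops at the ketone. Compound 7 is a simple tetraoxygenated benzene.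

**7 to 6 to 4.** The acetal C–O bond is cut to give phenol 6. The phenolic C–O bond is then traced back to the formyl carbon of aldehyde 4 (Dakin-type oxidation via formate 5). This exchange is what distinguishes O1 from O5 and O8 without any selective protection: O1 is born as the only free phenol after the other two are already benzylated.

**4 to 3 to 1.** The two benzyl ethers are cut, then the C5–O bond (Elbs oxidation via sulfate 2), arriving at o-vanillin 1. Compound 1 already holds the adjacent hydroxyl and methoxy groups that become O8 and the C7 methyl ether, its phenol directs the new oxygen to the para carbon, and its aldehyde is the latent O1.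

## Roads not taken

**Alternative 1:** The cut is the C3–C4 bond of ring C. Dialdehyde A1, a salicylaldehyde ether whose ether carbon carries ring B and a formyl group, would be treated with a triazolium-derived carbene. The Breslow intermediate of the aromatic aldehyde adds to the aliphatic aldehyde and closes ring C as dihydroflavonol A2.
- Merits: the closure is mild and organocatalytic. The route is convergent, and ring B comes from a gallate-type building block whose oxygen pattern is unambiguous. In that respect it is as safe as the chosen plan.
- Weak points: A1 holds an aldehyde α to both an aryl and an aryloxy group, which enolizes and oxidizes easily. Making it requires alkylating a hindered phenol with a secondary benzylic electrophile. The ring A aldehyde is electron-rich and flanked by two ortho oxygens, so it forms the Breslow intermediate slowly while the carbene can engage the aliphatic aldehyde with the wrong polarity.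
- Further cost: A2 is at the chromanone oxidation level, so a dehydrogenation in the presence of four benzyl ethers must follow, and the two stereocentres made are then destroyed.
- Comparison: the chosen plan is less convergent. Against that it keeps ring C at the final oxidation level from step 6 onward, uses three benzyl groups and not four, and needs no protection on ring B.

**Alternative 2:** The cut is O1–C8a. Acylhydroquinone A3, a 1,3-diketone with benzyloxy on its central carbon, would be oxidized at an anode to the acylquinone. The enol oxygen adds to the quinone carbon next to the acyl group, and further oxidation gives quinone A4, which must be reduced again before debenzylation.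
- Merits: ring A needs no protecting groups and no regiochemical decision, since O5 and O8 are simply the quinone oxygens. The oxidation is reagent-free. In ring A economy this road is clearly better than the six steps spent here on 13.
- Weak points: A4 is a methoxyquinone fused to a pyranone, a strong electrophile open to addition and to displacement of its methoxy group. It overshoots the oxidation level of the target, so a reduction is added. A3 must be assembled on a hydroquinone whose own hydroxyls compete in acylation. Carbon-centred attack of the diketone can compete with oxygen attack.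
- Comparison: the chosen plan has to set against the shorter ring A route that all redox-sensitive functionality stays masked until the final hydrogenolysis, that no electrochemical equipment is needed, and that ring B is made without a separately protected gallate unit.

**Alternative 3:** The cut is C4a–C5, with C8–C8a made beforehand by adding a metallated pyranone to a cyclobutenedione. Heating hydroxycyclobutenone A5 opens the four-membered ring to a dienylketene. A 6π-electrocyclization onto the pyranone C=C bond, followed by tautomerization, gives hydroquinone A6.
- Merits: the step is thermal and reagent-free. The placement of O5, O8 and the C7 methoxy follows entirely from the connectivity of A5. Like the chosen plan it leaves only hydrogenolysis afterwards.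
- Weak points: A5 needs a 4-pyranone that already carries ring B and the 3-oxygen and is metallated next to a Michael-accepting enone, so the whole right-hand half must be built first. The cyclobutenedione partner must carry hydrogen on one alkene carbon, a less accessible squaric acid derivative, and the nucleophile must pick the correct carbonyl. The electrocyclization onto the pyranone double bond needs high temperature, at which the air-sensitive A6 is formed.
- Comparison: this road is better for ring A, which needs no protection. The chosen plan is shorter to its key intermediate 18 and relies on ordinary enolate chemistry and not on a sensitive heteroaryl organometallic.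

Key step: step 10

Remark: the target is achiral, so no stereocentre is set anywhere; Weinreb amide 8 is taken as a purchasable reagent.

## Route

Step 1
Reactants: 1 o-vanillin (2-hydroxy-3-methoxybenzaldehyde)
Product: 3 2,5-dihydroxy-3-methoxybenzaldehyde, via potassium aryl sulfate 2 (not isolated)
Conditions: K2S2O8, aq. NaOH, 0 °C to rt; then conc. HCl, 80 °C
Reagents that add atoms: potassium peroxodisulfate, [K+].[K+].[O-]S(=O)(=O)OOS(=O)(=O)[O-]
Why: Elbs persulfate oxidation: the phenoxide of 1 is attacked at its free para carbon (C5) by peroxodisulfate and acid hydrolysis of sulfate 2 releases the hydroquinone, as in the classical conversion of salicylaldehyde to gentisaldehyde.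

Step 2
Reactants: 3 2,5-dihydroxy-3-methoxybenzaldehyde
Product: 4 2,5-bis(benzyloxy)-3-methoxybenzaldehyde
Conditions: BnBr, K2CO3, DMF, 60 °C, N2
Reagents that add atoms: benzyl bromide, BrCc1ccccc1
Why: Williamson etherification of both phenols; working under nitrogen keeps the hydroquinone from air oxidation in base.

Step 3
Reactants: 4 2,5-bis(benzyloxy)-3-methoxybenzaldehyde
Product: 6 2,5-bis(benzyloxy)-3-methoxyphenol, via aryl formate 5 (not isolated)
Conditions: mCPBA, CH2Cl2, 0 °C to rt; then K2CO3 (cat.), MeOH, rt
Reagents that add atoms: mCPBA (3-chloroperoxybenzoic acid), O=C(OO)c1cccc(Cl)c1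
Why: Dakin-type Baeyer–Villiger oxidation: the electron-rich aryl group with its ortho benzyloxy substituent migrates in preference to hydride, and mild methanolysis of formate 5 frees the phenol whose oxygen becomes O1.

Step 4
Reactants: 6 2,5-bis(benzyloxy)-3-methoxyphenol
Product: 7 2,5-bis(benzyloxy)-1-methoxy-3-(methoxymethoxy)benzene
Conditions: MOMCl, i-Pr2NEt, CH2Cl2, 0 °C to rt
Reagents that add atoms: chloromethyl methyl ether, COCCl
Why: Standard methoxymethyl protection of a phenol; the acetal both masks O1 and provides the directing group for the next step.

Step 5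
Reactants: 7 2,5-bis(benzyloxy)-1-methoxy-3-(methoxymethoxy)benzene; 8 2-(benzyloxy)-N-methoxy-N-methylacetamide
Product: 10 2-(benzyloxy)-1-[3,6-bis(benzyloxy)-4-methoxy-2-(methoxymethoxy)phenyl]ethan-1-one, via aryllithium 9 (not isolated)
Conditions: n-BuLi, TMEDA, THF, 0 °C; then 8, −78 to 0 °C; aq. NH4Cl
Reagents that add atoms: none
Why: Directed ortho-metalation: the chelating methoxymethoxy group, supported by the neighbouring benzyloxy group, should direct lithiation to the only hydrogen ortho to it (the future C4a), and the Weinreb amide gives the ketone through a stable chelated tetrahedral intermediate without over-addition.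

Step 6
Reactants: 10 2-(benzyloxy)-1-[3,6-bis(benzyloxy)-4-methoxy-2-(methoxymethoxy)phenyl]ethan-1-one; 11 diethyl oxalate
Product: 13 ethyl 3,5,8-tris(benzyloxy)-7-methoxy-4-oxo-4H-chromene-2-carboxylate, via diketo ester 12 (not isolated)
Conditions: LiN(SiMe3)2, THF, −78 °C, then 11, −78 to 0 °C; then conc. HCl, EtOH, 60 °C
Reagents that add atoms: none
Why: Crossed Claisen condensation of the α-benzyloxy ketone enolate with non-enolizable diethyl oxalate, then acid-induced loss of the methoxymethyl group and cyclodehydration of the phenol onto the α-keto ester carbonyl, the standard construction of chromone-2-carboxylates.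

Step 7
Reactants: 14 acetylacetone (pentane-2,4-dione)
Product: 15 3-diazopentane-2,4-dione
Conditions: 4-acetamidobenzenesulfonyl azide, Et3N, MeCN, 0 °C to rt
Reagents that add atoms: 4-acetamidobenzenesulfonyl azide, CC(=O)Nc1ccc(cc1)S(=O)(=O)N=[N+]=[N-]
Why: Regitz diazo transfer to an activated methylene compound.

Step 8
Reactants: 15 3-diazopentane-2,4-dione
Product: 16 3-methoxypentane-2,4-dione
Conditions: Rh2(OAc)4 (cat.), MeOH, ClCH2CH2Cl, 60 °C
Reagents that add atoms: methanol, CO
Why: Carbenoid O–H insertion: dirhodium tetraacetate converts the diazo diketone into a carbenoid that inserts into the O–H bond of methanol, a known reaction of 2-diazo-1,3-dicarbonyl compounds; the symmetrical precursor places the methoxy group on the central carbon without a regiochemical choice.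

Step 9
Reactants: 16 3-methoxypentane-2,4-dione; 13 ethyl 3,5,8-tris(benzyloxy)-7-methoxy-4-oxo-4H-chromene-2-carboxylate
Product: 18 1-[3,5,8-tris(benzyloxy)-7-methoxy-4-oxo-4H-chromen-2-yl]-4-methoxyhexane-1,3,5-trione, via dilithium dianion 17 (not isolated)
Conditions: 16 (3 equiv), LiN(i-Pr)2 (6 equiv), THF, −78 to 0 °C; then 13, −78 to −20 °C; AcOH
Reagents that add atoms: none
Why: Claisen-type acylation of a β-diketone dianion at its terminal carbon, a known route from esters to 1,3,5-triketones: the terminal carbanion of 17 is its most nucleophilic site, the ester carbonyl of 13 (a vinylogous oxalate) is the most electrophilic position, and excess dianion compensates for deprotonation of the acidic product; 18 is racemic at C4 and partly enolized.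

Step 10
Reactants: 18 1-[3,5,8-tris(benzyloxy)-7-methoxy-4-oxo-4H-chromen-2-yl]-4-methoxyhexane-1,3,5-trione
Product: 20 3,5,8-tris(benzyloxy)-2-(3,5-dihydroxy-4-methoxyphenyl)-7-methoxy-4H-chromen-4-one, via cyclic aldol 19 (not isolated)
Conditions: Cs2CO3, i-PrOH/THF, rt to 40 °C, Ar; then 1 M aq. HCl, rt
Reagents that add atoms: none
Why: Carbonate converts 18 into its enolates, and the small equilibrium share in which the terminal methyl ketone (C6) is enolized while C1 remains a ketone adds C6 to the C1 carbonyl, which the electron-poor chromon-2-yl group makes the most electrophilic of the three; this forms the C1'–C6' bond and gives cyclic aldol 19. Loss of water from 19 by an E1cB pathway and enolization of the two remaining ketones, completed on acidification, give the resorcinol, and the gain of aromaticity makes the sequence irreversible. The closest known reaction type is the base-mediated aldol aromatization of 1,3,5-triketones and triketo esters to resorcinols, as in diacetylacetone to orcinol and carbonate-induced resorcylate formation. Ring B closes in the 6-(enolexo)-exo-trig mode. No stereocentre is formed in 20; the centre at C4 of 18 and the stereoisomerism of 19 vanish on aromatization. The selectivity needed is carbocyclic aldol over O-cyclization to a 4-pyranone, over retro-Claisen cleavage and over nucleophilic opening of ring C at C2: the basic, weakly nucleophilic medium disfavours the acid-promoted pyranone closure, and the diketonate anion of the chain shields the chain carbonyls and C2 of the chromone from alkoxide. Regiochemistry is fixed by the substrate, since the methoxy-bearing C4 permits no other six-membered carbon–carbon closure and becomes C4' between the two new hydroxyls.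

Step 11
Reactants: 20 3,5,8-tris(benzyloxy)-2-(3,5-dihydroxy-4-methoxyphenyl)-7-methoxy-4H-chromen-4-one
Product: 21 3,5,8-trihydroxy-2-(3,5-dihydroxy-4-methoxyphenyl)-7-methoxy-4H-chromen-4-one
Conditions: H2 (1 atm), Pd/C, EtOAc/MeOH, rt; work-up under Ar
Reagents that add atoms: none
Why: Hydrogenolysis of aryl benzyl ethers over palladium on carbon; methyl ethers and the C2=C3 bond of the flavonol are not affected, and work-up under inert gas protects the 5,8-hydroquinone.

## Compound list

1 | o-vanillin (2-hydroxy-3-methoxybenzaldehyde) | COc1cccc(C=O)c1O | starting material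
2 | potassium 3-formyl-4-hydroxy-5-methoxyphenyl sulfate | COc1cc(OS(=O)(=O)[O-])cc(C=O)c1O.[K+] | intermediate
3 | 2,5-dihydroxy-3-methoxybenzaldehyde | COc1cc(O)cc(C=O)c1O | intermediate
4 | 2,5-bis(benzyloxy)-3-methoxybenzaldehyde | COc1cc(OCc2ccccc2)cc(C=O)c1OCc1ccccc1 | intermediate
5 | 2,5-bis(benzyloxy)-3-methoxyphenyl formate | COc1cc(OCc2ccccc2)cc(OC=O)c1OCc1ccccc1 | intermediate
6 | 2,5-bis(benzyloxy)-3-methoxyphenol | COc1cc(OCc2ccccc2)cc(O)c1OCc1ccccc1 | intermediate
7 | 2,5-bis(benzyloxy)-1-methoxy-3-(methoxymethoxy)benzene | COCOc1cc(OCc2ccccc2)cc(OC)c1OCc1ccccc1 | intermediate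
8 | 2-(benzyloxy)-N-methoxy-N-methylacetamide | CON(C)C(=O)COCc1ccccc1 | starting material
9 | [3,6-bis(benzyloxy)-4-methoxy-2-(methoxymethoxy)phenyl]lithium | COCOc1c([Li])c(OCc2ccccc2)cc(OC)c1OCc1ccccc1 | intermediate
10 | 2-(benzyloxy)-1-[3,6-bis(benzyloxy)-4-methoxy-2-(methoxymethoxy)phenyl]ethan-1-one | COCOc1c(C(=O)COCc2ccccc2)c(OCc2ccccc2)cc(OC)c1OCc1ccccc1 | intermediate
11 | diethyl oxalate | CCOC(=O)C(=O)OCC | starting material
12 | ethyl 3-(benzyloxy)-4-[3,6-bis(benzyloxy)-4-methoxy-2-(methoxymethoxy)phenyl]-2,4-dioxobutanoate (racemic, enolizable) | CCOC(=O)C(=O)C(OCc1ccccc1)C(=O)c1c(OCOC)c(OCc2ccccc2)c(OC)cc1OCc1ccccc1 | intermediate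
13 | ethyl 3,5,8-tris(benzyloxy)-7-methoxy-4-oxo-4H-chromene-2-carboxylate | CCOC(=O)c1oc2c(OCc3ccccc3)c(OC)cc(OCc3ccccc3)c2c(=O)c1OCc1ccccc1 | intermediate
14 | acetylacetone (pentane-2,4-dione) | CC(=O)CC(C)=O | starting material
15 | 3-diazopentane-2,4-dione | CC(=O)C(=[N+]=[N-])C(C)=O | intermediate
16 | 3-methoxypentane-2,4-dione | COC(C(C)=O)C(C)=O | intermediate
17 | dilithium 3-methoxypenta-1,3-diene-2,4-diolate (enolate geometry not defined) | [Li+].[Li+].C=C([O-])C(OC)=C(C)[O-] | intermediate
18 | 1-[3,5,8-tris(benzyloxy)-7-methoxy-4-oxo-4H-chromen-2-yl]-4-methoxyhexane-1,3,5-trione (racemic at C4, enolizable) | COc1cc(OCc2ccccc2)c2c(=O)c(OCc3ccccc3)c(C(=O)CC(=O)C(OC)C(C)=O)oc2c1OCc1ccccc1 | intermediate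
19 | 5-hydroxy-2-methoxy-5-[3,5,8-tris(benzyloxy)-7-methoxy-4-oxo-4H-chromen-2-yl]cyclohexane-1,3-dione (mixture of cis and trans isomers) | COc1cc(OCc2ccccc2)c2c(=O)c(OCc3ccccc3)c(C3(O)CC(=O)C(OC)C(=O)C3)oc2c1OCc1ccccc1 | intermediate
20 | 3,5,8-tris(benzyloxy)-2-(3,5-dihydroxy-4-methoxyphenyl)-7-methoxy-4H-chromen-4-one | COc1cc(OCc2ccccc2)c2c(=O)c(OCc3ccccc3)c(-c3cc(O)c(OC)c(O)c3)oc2c1OCc1ccccc1 | intermediate
21 | 3,5,8-trihydroxy-2-(3,5-dihydroxy-4-methoxyphenyl)-7-methoxy-4H-chromen-4-one (achiral) | COc1cc(O)c2c(=O)c(O)c(-c3cc(O)c(OC)c(O)c3)oc2c1O | target

## Step count and uncertain steps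

Total: 11 steps. Longest linear sequence: 9 steps (steps 1 to 6, then 9 to 11, from o-vanillin 1); steps 7 and 8 form a two-step side branch from acetylacetone 14.

**Step 10 (key step).** The most likely failures are three. An enol oxygen may close onto the far ketone, giving a 4-pyranone, if the aldol is slow or acid is added too early. Alkoxide may cleave the chain at the activated C1 ketone in a retro-Claisen reaction. A nucleophile may add at C2 and open ring C. All three stem from the high electrophilicity of the carbonyl attached to the chromone.

Fallback: abandon the ring B construction and attach ring B preformed, setting out from ketone 10 and returning to the route at 21. The lithium enolate of 10 would be acylated with methyl 3,5-bis(benzyloxy)-4-methoxybenzoate F1, made by benzylating commercial methyl 3,5-dihydroxy-4-methoxybenzoate. This gives 2-(benzyloxy)-1-[3,5-bis(benzyloxy)-4-methoxyphenyl]-3-[3,6-bis(benzyloxy)-4-methoxy-2-(methoxymethoxy)phenyl]propane-1,3-dione F2. Hydrochloric acid in ethanol then removes the methoxymethyl group and cyclodehydrates to 3,5,8-tris(benzyloxy)-2-[3,5-bis(benzyloxy)-4-methoxyphenyl]-7-methoxy-4H-chromen-4-one F3. Hydrogenolysis over Pd/C removes all five benzyl groups and gives 21.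

**Step 9.** The carbon nucleophile may add in conjugate fashion at C2 of the chromone with ring opening, and proton transfer from the acidic triketone to the dianion may stall the acylation, so that a large excess of a strongly basic reagent is in contact with the chromone.

Fallback: mask the diketone as an isoxazole, setting out from 16 and 13 and returning at 18. Condensing 16 with hydroxylamine hydrochloride gives 4-methoxy-3,5-dimethylisoxazole F4. Lateral lithiation of its 5-methyl group (n-BuLi, THF, −78 °C) and acylation with ester 13 give 2-(4-methoxy-3-methylisoxazol-5-yl)-1-[3,5,8-tris(benzyloxy)-7-methoxy-4-oxo-4H-chromen-2-yl]ethan-1-one F5. Reductive N–O cleavage with Mo(CO)6 in wet acetonitrile, which leaves benzyl ethers intact, gives (4E)-5-amino-4-methoxy-1-[3,5,8-tris(benzyloxy)-7-methoxy-4-oxo-4H-chromen-2-yl]hex-4-ene-1,3-dione F6. Mild aqueous acid hydrolyses this enaminone to 18.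

**Step 5.** Lithiation may also occur at the other ring hydrogen, which lies between the methoxy and a benzyloxy group, or at a benzylic CH2 followed by Wittig rearrangement.

Fallback: fix the regiochemistry through the free phenol, setting out from 6 and returning at 10. Magnesium-mediated ortho-formylation of 6 (MgCl2, Et3N, paraformaldehyde, MeCN, reflux) can only occur at the single free ortho carbon and gives 3,6-bis(benzyloxy)-2-hydroxy-4-methoxybenzaldehyde F7. Methoxymethyl protection gives 3,6-bis(benzyloxy)-4-methoxy-2-(methoxymethoxy)benzaldehyde F8. Addition of benzyloxymethyllithium (from Bu3SnCH2OBn and n-BuLi) gives racemic 2-(benzyloxy)-1-[3,6-bis(benzyloxy)-4-methoxy-2-(methoxymethoxy)phenyl]ethan-1-ol F9, and Dess–Martin oxidation gives 10.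

**Step 1.** The persulfate oxidation may stop at low conversion or over-oxidize the electron-rich hydroquinone to quinone-derived tars.

Fallback: introduce the C5 oxygen by cross-coupling, setting out from 1 and returning at 4. Bromination of 1 para to the hydroxyl (Br2, NaOAc, AcOH) gives 5-bromo-2-hydroxy-3-methoxybenzaldehyde F10. Benzylation gives 2-(benzyloxy)-5-bromo-3-methoxybenzaldehyde F11. Palladium-catalysed C–O coupling with benzyl alcohol (Pd2(dba)3, a bulky biarylphosphine, Cs2CO3, toluene, 90 °C) gives 4.

## Further compounds

F1 | step 10 | methyl 3,5-bis(benzyloxy)-4-methoxybenzoate | COC(=O)c1cc(OCc2ccccc2)c(OC)c(OCc2ccccc2)c1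
F2 | step 10 | 2-(benzyloxy)-1-[3,5-bis(benzyloxy)-4-methoxyphenyl]-3-[3,6-bis(benzyloxy)-4-methoxy-2-(methoxymethoxy)phenyl]propane-1,3-dione (racemic, enolizable) | COCOc1c(C(=O)C(OCc2ccccc2)C(=O)c2cc(OCc3ccccc3)c(OC)c(OCc3ccccc3)c2)c(OCc2ccccc2)cc(OC)c1OCc1ccccc1
F3 | step 10 | 3,5,8-tris(benzyloxy)-2-[3,5-bis(benzyloxy)-4-methoxyphenyl]-7-methoxy-4H-chromen-4-one | COc1cc(OCc2ccccc2)c2c(=O)c(OCc3ccccc3)c(-c3cc(OCc4ccccc4)c(OC)c(OCc4ccccc4)c3)oc2c1OCc1ccccc1
F4 | step 9 | 4-methoxy-3,5-dimethylisoxazole | COc1c(C)noc1C
F5 | step 9 | 2-(4-methoxy-3-methylisoxazol-5-yl)-1-[3,5,8-tris(benzyloxy)-7-methoxy-4-oxo-4H-chromen-2-yl]ethan-1-one | COc1cc(OCc2ccccc2)c2c(=O)c(OCc3ccccc3)c(C(=O)Cc3onc(C)c3OC)oc2c1OCc1ccccc1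
F6 | step 9 | (4E)-5-amino-4-methoxy-1-[3,5,8-tris(benzyloxy)-7-methoxy-4-oxo-4H-chromen-2-yl]hex-4-ene-1,3-dione | COc1cc(OCc2ccccc2)c2c(=O)c(OCc3ccccc3)c(C(=O)CC(=O)/C(OC)=C(\N)C)oc2c1OCc1ccccc1
F7 | step 5 | 3,6-bis(benzyloxy)-2-hydroxy-4-methoxybenzaldehyde | COc1cc(OCc2ccccc2)c(C=O)c(O)c1OCc1ccccc1
F8 | step 5 | 3,6-bis(benzyloxy)-4-methoxy-2-(methoxymethoxy)benzaldehyde | COCOc1c(C=O)c(OCc2ccccc2)cc(OC)c1OCc1ccccc1
F9 | step 5 | 2-(benzyloxy)-1-[3,6-bis(benzyloxy)-4-methoxy-2-(methoxymethoxy)phenyl]ethan-1-ol (racemic) | COCOc1c(C(O)COCc2ccccc2)c(OCc2ccccc2)cc(OC)c1OCc1ccccc1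
F10 | step 1 | 5-bromo-2-hydroxy-3-methoxybenzaldehyde | COc1cc(Br)cc(C=O)c1O
F11 | step 1 | 2-(benzyloxy)-5-bromo-3-methoxybenzaldehyde | COc1cc(Br)cc(C=O)c1OCc1ccccc1
A1 | alternative 1 | 3,6-bis(benzyloxy)-2-{1-[3,5-bis(benzyloxy)-4-methoxyphenyl]-2-oxoethoxy}-4-methoxybenzaldehyde (racemic) | COc1cc(OCc2ccccc2)c(C=O)c(OC(C=O)c2cc(OCc3ccccc3)c(OC)c(OCc3ccccc3)c2)c1OCc1ccccc1
A2 | alternative 1 | 5,8-bis(benzyloxy)-2-[3,5-bis(benzyloxy)-4-methoxyphenyl]-3-hydroxy-7-methoxychroman-4-one (racemic, mixture of diastereomers) | COc1cc(OCc2ccccc2)c2c(c1OCc1ccccc1)OC(c1cc(OCc3ccccc3)c(OC)c(OCc3ccccc3)c1)C(O)C2=O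
A3 | alternative 2 | 2-(benzyloxy)-1-[3,5-bis(benzyloxy)-4-methoxyphenyl]-3-(2,5-dihydroxy-4-methoxyphenyl)propane-1,3-dione (racemic, enolizable) | COc1cc(O)c(C(=O)C(OCc2ccccc2)C(=O)c2cc(OCc3ccccc3)c(OC)c(OCc3ccccc3)c2)cc1O
A4 | alternative 2 | 3-(benzyloxy)-2-[3,5-bis(benzyloxy)-4-methoxyphenyl]-7-methoxy-4H-chromene-4,5,8-trione | COC1=CC(=O)c2c(=O)c(OCc3ccccc3)c(-c3cc(OCc4ccccc4)c(OC)c(OCc4ccccc4)c3)oc2C1=O
A5 | alternative 3 | 4-{5-(benzyloxy)-6-[3,5-bis(benzyloxy)-4-methoxyphenyl]-4-oxo-4H-pyran-2-yl}-4-hydroxy-3-methoxycyclobut-2-en-1-one (racemic) | COC1=CC(=O)C1(O)c1cc(=O)c(OCc2ccccc2)c(-c2cc(OCc3ccccc3)c(OC)c(OCc3ccccc3)c2)o1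
A6 | alternative 3 | 3-(benzyloxy)-2-[3,5-bis(benzyloxy)-4-methoxyphenyl]-5,8-dihydroxy-7-methoxy-4H-chromen-4-one | COc1cc(O)c2c(=O)c(OCc3ccccc3)c(-c3cc(OCc4ccccc4)c(OC)c(OCc4ccccc4)c3)oc2c1O
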